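**Retrosynthetic overview**
- The C3'–CH2 bond is cut last. The acid-sensitive prenyl group goes onto 3'-bromobiochanin A by a neutral Stille coupling, after all Lewis-acid chemistry is finished.
- Key disconnection: the O1–C2 bond of the pyranone. A one-carbon isocyanide is inserted into the 2'-O–H of a 2,4,6-trihydroxydeoxybenzoin, and the amine is then lost.
- The C4–C4a bond comes from Friedel–Crafts acylation of phloroglucinol with (3-bromo-4-methoxyphenyl)acetic acid.
- Ring order: rings A and B are bought. Ring C is the only ring built, in step 2.

Assumption: the target has no stereocentre and no stereogenic double bond, so it is one achiral compound and no stereocontrol is needed.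

**Step 1**
Reactants: 1 phloroglucinol (benzene-1,3,5-triol, anhydrous); 2 (3-bromo-4-methoxyphenyl)acetic acid
Product: 3 deoxybenzoin 2-(3-bromo-4-methoxyphenyl)-1-(2,4,6-trihydroxyphenyl)ethan-1-one
Conditions: BF3·OEt2 (neat, ca. 8 equiv), 75 °C, 2 h; then aq NaOAc, filter
Reagents that add atoms: none
Why: In this Friedel–Crafts C-acylation BF3 activates the acid, phloroglucinol offers only one kind of very nucleophilic C–H, and the ketone is deactivated as its boron chelate so that acylation stops at one acyl group, while the aryl bromide and methyl ether are inert and no stereocentre forms.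

**Step 2**
Reactants: 3 deoxybenzoin 2-(3-bromo-4-methoxyphenyl)-1-(2,4,6-trihydroxyphenyl)ethan-1-one
Product: 5 bromoisoflavone 3-(3-bromo-4-methoxyphenyl)-5,7-dihydroxy-4H-chromen-4-one (3'-bromobiochanin A), via aryl N-tert-butylformimidate 4 (not isolated)
Conditions: t-BuNC (3 equiv), Cu2O (10 mol %), 1,4-dioxane, 90 °C, Ar; then 1 M HCl/THF, rt
Reagents that add atoms: tert-butyl isocyanide, CC(C)(C)[N+]#[C-]
Why: Proposed new method: the Cu(I) aryloxide formed from 3 and Cu2O binds t-BuNC, undergoes 1,1-migratory insertion and is protonated to aryl formimidate 4 (the new O1–C2 bond), whose C=N carbon is then attacked by the enol of the neighbouring benzylic ketone in a favoured 6-(enolendo)-exo-trig closure followed by irreversible loss of t-BuNH2 to the γ-pyrone, while formimidates at the other hydroxyls exchange back or hydrolyse in the acidic work-up and the neutral soft-metal conditions spare the nucleophilic ring-A carbons, the aryl bromide and the methyl ether; the closest known reaction types are Cu(I)-catalysed isocyanide insertion into O–H, N–H and active C–H bonds, isocyanides as CH donors in benzoxazole synthesis, and the O-formylation/aldol closure of 2'-hydroxydeoxybenzoins; no stereocentre forms.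

**Step 3**
Reactants: 5 bromoisoflavone (3'-bromobiochanin A); 6 tributyl(3-methylbut-2-en-1-yl)stannane
Product: 7 5,7-dihydroxy-3-[4-methoxy-3-(3-methylbut-2-en-1-yl)phenyl]-4H-chromen-4-one (3'-prenylbiochanin A, target)
Conditions: 6 (1.8 equiv), Pd(PPh3)4 (5 mol %), degassed DMF, 100 °C, Ar
Reagents that add atoms: none
Why: This Stille cross-coupling is base-free and so leaves the two free phenols and the base-sensitive pyranone untouched, reductive elimination from the aryl-Pd-(η3-prenyl) species occurs at the unsubstituted CH2 terminus to give the linear prenyl arene, the 4'-OMe group rules out chroman formation, and no stereocentre forms.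

**Compound list**
1 | phloroglucinol (benzene-1,3,5-triol) | Oc1cc(O)cc(O)c1 | starting material
2 | (3-bromo-4-methoxyphenyl)acetic acid | COc1ccc(CC(=O)O)cc1Br | starting material
3 | 2-(3-bromo-4-methoxyphenyl)-1-(2,4,6-trihydroxyphenyl)ethan-1-one | COc1ccc(CC(=O)c2c(O)cc(O)cc2O)cc1Br | intermediate
4 | 2-[(3-bromo-4-methoxyphenyl)acetyl]-3,5-dihydroxyphenyl (E)-N-tert-butylformimidate (not isolated) | CC(C)(C)/N=C/Oc1cc(O)cc(O)c1C(=O)Cc1ccc(OC)c(Br)c1 | intermediate
5 | 3-(3-bromo-4-methoxyphenyl)-5,7-dihydroxy-4H-chromen-4-one (3'-bromobiochanin A) | COc1ccc(-c2coc3cc(O)cc(O)c3c2=O)cc1Br | intermediate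
6 | tributyl(3-methylbut-2-en-1-yl)stannane | CCCC[Sn](CCCC)(CCCC)CC=C(C)C | starting material
7 | 5,7-dihydroxy-3-[4-methoxy-3-(3-methylbut-2-en-1-yl)phenyl]-4H-chromen-4-one (achiral) | COc1ccc(-c2coc3cc(O)cc(O)c3c2=O)cc1CC=C(C)C | target

Total step count: 3. Longest linear sequence: 3.

**Steps most likely to fail, with fallbacks**

(i) The new ring closure (step 2) carries the most risk.
- Insertion into the hydrogen-bonded 2'-OH may be slow.
- The liberated t-BuNH2 consumes isocyanide under Cu(I), which is why 3 equiv are used.
- Formimidate left on O-7 has to hydrolyse cleanly in the work-up.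

The fallback is known chemistry, sets out from 3 and comes back at 5. It is a Vilsmeier-type C-formylation with DMF, MeSO2Cl and BF3·OEt2 at 50 to 90 °C. The iminium reagent attacks the benzylic carbon of the boron-chelated ketone. This gives the dimethylaminomethylene ketone 2-(3-bromo-4-methoxyphenyl)-3-(dimethylamino)-1-(2,4,6-trihydroxyphenyl)prop-2-en-1-one F1. F1 closes through the 2'-OH with loss of the amine. This is the standard closure for polyhydroxyisoflavones, and it can be run directly in the acylation pot of step 1.

(ii) The prenyl coupling (step 3) has three failure modes.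
- Some branched 1,1-dimethylallyl isomer may form.
- The acidic 7-OH may protodestannylate 6.
- Pd–H may shift the alkene into conjugation with ring B.

The fallback sets out from 5 and comes back at 7, and it builds the prenyl group by metathesis. First comes a Suzuki–Miyaura coupling with allylboronic acid pinacol ester (Pd(dppf)Cl2, K2CO3, dioxane/H2O, 80 °C). It gives 3-(3-allyl-4-methoxyphenyl)-5,7-dihydroxy-4H-chromen-4-one F2, which has no regiochemical ambiguity. Olefin cross-metathesis with excess 2-methylbut-2-ene (Grubbs second-generation catalyst, CH2Cl2, 40 °C) then gives 7.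

(iii) The acylation (step 1) may give incomplete conversion or diacylation if the phloroglucinol is wet or the stoichiometry drifts. The fallback sets out from 1 and comes back at 3, and it is a Houben–Hoesch reaction. Compound 1 and purchased (3-bromo-4-methoxyphenyl)acetonitrile F3 are treated with dry HCl and ZnCl2 in Et2O at 0 °C. This precipitates 2-(3-bromo-4-methoxyphenyl)-1-(2,4,6-trihydroxyphenyl)ethan-1-iminium chloride F4. F4 is filtered off and hydrolysed in boiling water to 3.

**Further compounds**
F1 | step 2 | 2-(3-bromo-4-methoxyphenyl)-3-(dimethylamino)-1-(2,4,6-trihydroxyphenyl)prop-2-en-1-one (push-pull C=C, configurationally labile, not isolated) | CN(C)C=C(C(=O)c1c(O)cc(O)cc1O)c1ccc(OC)c(Br)c1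
F2 | step 3 | 3-(3-allyl-4-methoxyphenyl)-5,7-dihydroxy-4H-chromen-4-one | C=CCc1cc(-c2coc3cc(O)cc(O)c3c2=O)ccc1OC
F3 | step 1 | (3-bromo-4-methoxyphenyl)acetonitrile (purchased for the fallback) | COc1ccc(CC#N)cc1Br
F4 | step 1 | 2-(3-bromo-4-methoxyphenyl)-1-(2,4,6-trihydroxyphenyl)ethan-1-iminium chloride | COc1ccc(CC(=[NH2+])c2c(O)cc(O)cc2O)cc1Br.[Cl-]
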